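**Retrosynthetic overview**

1. Target ⇐ cleavage of two MOM acetals ⇐ aromatic Claisen rearrangement of an O8 (2-methylbut-3-en-2-yl) ether, which places the prenyl group on C7 of the chroman and frees 8-OH.
2. Flavanone C2–aryl bond ⇐ palladium-catalysed asymmetric conjugate addition of a chroman-6-ylboronic acid (from sterically controlled C–H borylation) to 5,7-bis(methoxymethoxy)chromone; rings A and C arrive together and C2 is set on attachment.
3. Dihydropyran ring ⇐ 6-exo closure of O1–C2 (phenol onto an isopropenyl group) ⇐ three-component conjunctive coupling of an aryl bromide, a vinyl unit and an isopropenylboronate, which makes C4a–C4 and C3–C2 and sets C3.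
4. Enabling feature: in the dihydropyran ring fused to ring B, the carbinol carbon C3 and the benzylic C4 form a CH(OH)–CH2 unit between arene carbon C4a and the gem-dimethyl carbon C2. This is a vinylboron unit in disguise: boron on C3 becomes OH with retention, the arene enters at C4, and C2 arrives as the migrating isopropenyl carbon.
5. Ring order: ring B (purchased) → dihydropyran ring → rings A and C (as the chromone).

Key step: step 2

Remark: (Rp,Rp)-MandyPhos (a 1,1′-bis(diarylphosphino)-2,2′-bis[α-(dimethylamino)benzyl]ferrocene, step 2) and (R)-t-BuPyOx (4-tert-butyl-2-(pyridin-2-yl)-4,5-dihydrooxazole, step 7) are assigned by analogy as the antipodes giving the drawn (S) centres, the mirror-image ligand being used if a model run shows the opposite sense; 13 is taken as purchasable.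

**Route**

Step 1
Reactants: 1 3-bromocatechol
Product: 2 1-bromo-2,3-bis(methoxymethoxy)benzene
Conditions: MOMCl (2.5 equiv), i-Pr2NEt, CH2Cl2, 0 °C to rt
Reagents that add atoms: chloromethyl methyl ether, COCCl
Why: Twofold O-alkylation of the phenols (MOM protection) masks both acidic hydroxyls for the borate chemistry of step 2; no stereocentre is involved.

Step 2
Reactants: 2 1-bromo-2,3-bis(methoxymethoxy)benzene; 3 isopropenylboronic acid pinacol ester; 4 vinylmagnesium bromide
Product: 7 (2S)-1-[2,3-bis(methoxymethoxy)phenyl]-3-methylbut-3-en-2-ol, via bis(alkenyl)borate 5 (not isolated), via allylboronate 6 (not isolated)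
Conditions: 3, 4 (THF), 0 °C to rt; NaOTf, Pd(OAc)2 (2 mol%), (Rp,Rp)-MandyPhos (2.4 mol%), 2, THF, 60 °C; then 3 M NaOH, 30% H2O2, 0 °C to rt
Reagents that add atoms: hydrogen peroxide, OO
Why: Vinylmagnesium bromide adds to boronate 3 to give the four-coordinate borate 5; zerovalent palladium inserts into the C–Br bond of 2, NaOTf removes bromide, and the cationic arylpalladium binds the unsubstituted vinyl group of 5, triggering a 1,2-metalate shift of the isopropenyl group from boron to the boron-bearing carbon (the future C3–C2 bond) while palladium takes the terminal carbon; reductive elimination then makes the aryl–CH2 bond (the future C4a–C4 bond) and alkaline H2O2 converts C–B into C–OH with retention. The closest known reaction type is the enantioselective palladium-catalysed conjunctive cross-coupling of bis(alkenyl)borates with a MandyPhos ligand, in its variant for Grignard-derived borates and aryl bromides with NaOTf as halide scavenger. No ring is closed in this step; it lays the open C4–C3–C2 chain on ring B with the isopropenyl group placed for the 6-exo closure of O1–C2 in step 3. The new stereocentre C3 is set by the chiral bisphosphine, which selects the face of the palladium-bound vinyl group to which the isopropenyl group migrates anti to the metal, and the stereospecific oxidation carries it over unchanged. The step needs chemoselectivity between the two alkenyl groups on boron: the unsubstituted vinyl group is the better ligand for the bulky arylpalladium and acts as acceptor while the α-methyl-substituted isopropenyl group migrates, and the single ortho substituent of 2 (OMOM) should leave oxidative addition feasible.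

Step 3
Reactants: 7 (2S)-1-[2,3-bis(methoxymethoxy)phenyl]-3-methylbut-3-en-2-ol
Product: 9 (3S)-2,2-dimethylchromane-3,8-diol, via catechol 8 (not isolated)
Conditions: TsOH·H2O (0.2 equiv), MeOH, 45 °C; then MeOH off, PhMe, 60 °C
Reagents that add atoms: none
Why: Acid methanolysis removes both MOM acetals and the same acid then promotes Markovnikov intramolecular hydroalkoxylation of the 1,1-disubstituted alkene (6-exo-trig), for which only the phenol ortho to the side chain can reach a six-membered ring; C3 is not touched.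

Step 4
Reactants: 9 (3S)-2,2-dimethylchromane-3,8-diol
Product: 10 (3S)-8-[(tert-butyldimethylsilyl)oxy]-2,2-dimethylchroman-3-ol
Conditions: TBSCl (1.1 equiv), imidazole, DMF, 0 °C
Reagents that add atoms: tert-butyldimethylsilyl chloride, CC(C)(C)[Si](C)(C)Cl
Why: Chemoselective silylation of the phenol over the hindered secondary alcohol next to the quaternary carbon gives a bulky, non-aromatic protecting group that also shields C7 in step 5.

Step 5
Reactants: 10 (3S)-8-[(tert-butyldimethylsilyl)oxy]-2,2-dimethylchroman-3-ol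
Product: 12 [(3S)-8-[(tert-butyldimethylsilyl)oxy]-3-hydroxy-2,2-dimethylchroman-6-yl]boronic acid, via bis(boryl) compound 11 (not isolated)
Conditions: [Ir(cod)OMe]2 (1.5 mol%), 4,4′-di-tert-butyl-2,2′-bipyridine (3 mol%), B2pin2 (1.3 equiv), THF, 70 °C; then NaIO4, NH4OAc, acetone/H2O, rt
Reagents that add atoms: bis(pinacolato)diboron, CC1(C)OB(OC1(C)C)B1OC(C)(C)C(C)(C)O1; water, O
Why: Sterically controlled iridium-catalysed aromatic C–H borylation should occur at C6, the only ring C–H without an ortho substituent (the alcohol is carried as its borate ester), and periodate cleavage of the pinacol esters releases the boronic acid and the alcohol.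

Step 6
Reactants: 13 5,7-dihydroxychromone
Product: 14 5,7-bis(methoxymethoxy)-4H-chromen-4-one
Conditions: NaH (2.5 equiv), MOMCl (2.5 equiv), DMF, 0 °C to rt
Reagents that add atoms: chloromethyl methyl ether, COCCl
Why: O-alkylation of both phenoxides (MOM protection), the sodium salt being needed for the chelated 5-OH.

Step 7
Reactants: 12 [(3S)-8-[(tert-butyldimethylsilyl)oxy]-3-hydroxy-2,2-dimethylchroman-6-yl]boronic acid; 14 5,7-bis(methoxymethoxy)-4H-chromen-4-one
Product: 15 (2S)-2-[(3S)-8-[(tert-butyldimethylsilyl)oxy]-3-hydroxy-2,2-dimethylchroman-6-yl]-5,7-bis(methoxymethoxy)chroman-4-one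
Conditions: Pd(OCOCF3)2 (5 mol%), (R)-t-BuPyOx (6 mol%), NH4PF6 (30 mol%), H2O (5 equiv), ClCH2CH2Cl, 60 °C
Reagents that add atoms: none
Why: Palladium-catalysed asymmetric conjugate addition of an arylboronic acid to a chromone: the cationic arylpalladium, free of ortho substituents, inserts the C2=C3 bond from the face set by the pyridine-oxazoline ligand and protonolysis of the palladium enolate gives the flavanone, so C2 is catalyst-controlled and the remote C3 centre of the chroman has no say.

Step 8
Reactants: 15 (2S)-2-[(3S)-8-[(tert-butyldimethylsilyl)oxy]-3-hydroxy-2,2-dimethylchroman-6-yl]-5,7-bis(methoxymethoxy)chroman-4-one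
Product: 16 (2S)-2-[(3S)-3,8-dihydroxy-2,2-dimethylchroman-6-yl]-5,7-bis(methoxymethoxy)chroman-4-one
Conditions: KHF2 (2 equiv), MeOH, rt
Reagents that add atoms: none
Why: Bifluoride cleaves phenolic silyl ethers selectively under near-neutral conditions that should leave the MOM acetals and the base-sensitive flavanone C2 centre intact.

Step 9
Reactants: 17 2-methylbut-3-en-2-ol
Product: 18 tert-butyl 2-methylbut-3-en-2-yl carbonate
Conditions: n-BuLi, THF, 0 °C; then Boc2O, 0 °C to rt
Reagents that add atoms: di-tert-butyl dicarbonate, CC(C)(C)OC(=O)OC(=O)OC(C)(C)C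
Why: Acylation of the lithium alkoxide with the dicarbonate gives the mixed tertiary allylic carbonate.

Step 10
Reactants: 16 (2S)-2-[(3S)-3,8-dihydroxy-2,2-dimethylchroman-6-yl]-5,7-bis(methoxymethoxy)chroman-4-one; 18 tert-butyl 2-methylbut-3-en-2-yl carbonate
Product: 19 (2S)-2-[(3S)-3-hydroxy-2,2-dimethyl-8-[(2-methylbut-3-en-2-yl)oxy]chroman-6-yl]-5,7-bis(methoxymethoxy)chroman-4-one
Conditions: Pd(PPh3)4 (5 mol%), 18 (1.5 equiv), THF, 0 °C
Reagents that add atoms: none
Why: Decarboxylative allylic etherification with zerovalent palladium (Tsuji–Trost type): the only free phenol attacks the 1,1-dimethylallyl palladium cation at its substituted terminus under kinetic control at low temperature, without added base that could open the flavanone.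

Step 11
Reactants: 19 (2S)-2-[(3S)-3-hydroxy-2,2-dimethyl-8-[(2-methylbut-3-en-2-yl)oxy]chroman-6-yl]-5,7-bis(methoxymethoxy)chroman-4-one
Product: 20 (2S)-2-[(3S)-3,8-dihydroxy-2,2-dimethyl-7-(3-methylbut-2-en-1-yl)chroman-6-yl]-5,7-bis(methoxymethoxy)chroman-4-one
Conditions: Eu(fod)3 (10 mol%), CHCl3, 60 °C
Reagents that add atoms: none
Why: Lewis-acid-promoted aromatic Claisen rearrangement: C7 is the only ortho position bearing hydrogen (the other carries the ring oxygen), so the allyl unit arrives there with inversion of its termini as a normal prenyl group and tautomerisation regenerates the 8-OH.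

Step 12
Reactants: 20 (2S)-2-[(3S)-3,8-dihydroxy-2,2-dimethyl-7-(3-methylbut-2-en-1-yl)chroman-6-yl]-5,7-bis(methoxymethoxy)chroman-4-one
Product: 21 (2S)-2-[(3S)-3,8-dihydroxy-2,2-dimethyl-7-(3-methylbut-2-en-1-yl)chroman-6-yl]-5,7-dihydroxychroman-4-one
Conditions: 3 M HCl (aq), MeOH, 45 °C
Reagents that add atoms: none
Why: Mild acid methanolysis of the two aryl MOM acetals, under which the prenyl group beside the free phenol, the secondary alcohol and both stereocentres are expected to persist.

**Compound list**

1 | 3-bromocatechol (3-bromobenzene-1,2-diol) | Oc1cccc(Br)c1O | starting material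
2 | 1-bromo-2,3-bis(methoxymethoxy)benzene | COCOc1cccc(Br)c1OCOC | intermediate
3 | isopropenylboronic acid pinacol ester | C=C(C)B1OC(C)(C)C(C)(C)O1 | starting material
4 | vinylmagnesium bromide | C=C[Mg]Br | starting material
5 | bromomagnesium isopropenyl(pinacolato)vinylborate | C=C[B-]1(C(C)=C)OC(C)(C)C(C)(C)O1.[Mg+]Br | intermediate
6 | 2-[(2S)-1-[2,3-bis(methoxymethoxy)phenyl]-3-methylbut-3-en-2-yl]-4,4,5,5-tetramethyl-1,3,2-dioxaborolane | C=C(C)[C@@H](B1OC(C)(C)C(C)(C)O1)Cc1cccc(OCOC)c1OCOC | intermediate
7 | (2S)-1-[2,3-bis(methoxymethoxy)phenyl]-3-methylbut-3-en-2-ol | C=C(C)[C@@H](O)Cc1cccc(OCOC)c1OCOC | intermediate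
8 | 3-[(2S)-2-hydroxy-3-methylbut-3-en-1-yl]benzene-1,2-diol | C=C(C)[C@@H](O)Cc1cccc(O)c1O | intermediate
9 | (3S)-2,2-dimethylchromane-3,8-diol | Oc1cccc2c1OC(C)(C)[C@@H](O)C2 | intermediate
10 | (3S)-8-[(tert-butyldimethylsilyl)oxy]-2,2-dimethylchroman-3-ol | CC(C)(C)[Si](C)(C)Oc1cccc2c1OC(C)(C)[C@@H](O)C2 | intermediate
11 | (3S)-8-[(tert-butyldimethylsilyl)oxy]-2,2-dimethyl-6-(pinacolatoboryl)chroman-3-yl pinacol borate | CC(C)(C)[Si](C)(C)Oc1cc(B3OC(C)(C)C(C)(C)O3)cc2c1OC(C)(C)[C@@H](OB3OC(C)(C)C(C)(C)O3)C2 | intermediate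
12 | [(3S)-8-[(tert-butyldimethylsilyl)oxy]-3-hydroxy-2,2-dimethylchroman-6-yl]boronic acid | CC(C)(C)[Si](C)(C)Oc1cc(B(O)O)cc2c1OC(C)(C)[C@@H](O)C2 | intermediate
13 | 5,7-dihydroxychromone (5,7-dihydroxy-4H-chromen-4-one) | O=c1ccoc2cc(O)cc(O)c12 | starting material
14 | 5,7-bis(methoxymethoxy)-4H-chromen-4-one | O=c1ccoc2cc(OCOC)cc(OCOC)c12 | intermediate
15 | (2S)-2-[(3S)-8-[(tert-butyldimethylsilyl)oxy]-3-hydroxy-2,2-dimethylchroman-6-yl]-5,7-bis(methoxymethoxy)chroman-4-one | CC(C)(C)[Si](C)(C)Oc1cc([C@@H]2CC(=O)c3c(OCOC)cc(OCOC)cc3O2)cc2c1OC(C)(C)[C@@H](O)C2 | intermediate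
16 | (2S)-2-[(3S)-3,8-dihydroxy-2,2-dimethylchroman-6-yl]-5,7-bis(methoxymethoxy)chroman-4-one | Oc1cc([C@@H]2CC(=O)c3c(OCOC)cc(OCOC)cc3O2)cc2c1OC(C)(C)[C@@H](O)C2 | intermediate
17 | 2-methylbut-3-en-2-ol | C=CC(C)(C)O | starting material
18 | tert-butyl 2-methylbut-3-en-2-yl carbonate | C=CC(C)(C)OC(=O)OC(C)(C)C | intermediate
19 | (2S)-2-[(3S)-3-hydroxy-2,2-dimethyl-8-[(2-methylbut-3-en-2-yl)oxy]chroman-6-yl]-5,7-bis(methoxymethoxy)chroman-4-one | C=CC(C)(C)Oc1cc([C@@H]2CC(=O)c3c(OCOC)cc(OCOC)cc3O2)cc2c1OC(C)(C)[C@@H](O)C2 | intermediate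
20 | (2S)-2-[(3S)-3,8-dihydroxy-2,2-dimethyl-7-(3-methylbut-2-en-1-yl)chroman-6-yl]-5,7-bis(methoxymethoxy)chroman-4-one | CC(C)=CCc1c([C@@H]2CC(=O)c3c(OCOC)cc(OCOC)cc3O2)cc2c(c1O)OC(C)(C)[C@@H](O)C2 | intermediate
21 | (2S)-2-[(3S)-3,8-dihydroxy-2,2-dimethyl-7-(3-methylbut-2-en-1-yl)chroman-6-yl]-5,7-dihydroxychroman-4-one | CC(C)=CCc1c([C@@H]2CC(=O)c3c(O)cc(O)cc3O2)cc2c(c1O)OC(C)(C)[C@@H](O)C2 | target

**Step count and risks**

Total: 12 steps. Longest linear sequence: 10 steps (steps 1, 2, 3, 4, 5, 7, 8, 10, 11, 12); steps 6 and 9 are side branches.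

The three steps most likely to fail:

**Step 2.** The two alkenyl groups on boron may exchange roles (isopropenyl activated, vinyl migrating). Oxidative addition beside the ortho acetal oxygen may be slow enough for the borate to decompose, or facial selection at C3 may be poor. The fallback builds the ring first and sets C3 by epoxidation. From 2, bromine–magnesium exchange (i-PrMgCl·LiCl, THF) and addition to 3-methylbut-2-enal would give 1-[2,3-bis(methoxymethoxy)phenyl]-3-methylbut-2-en-1-ol F1. Acid (TsOH·H2O, MeOH, 45 °C) would remove the acetals and close the ring by dehydrative cyclisation through the ortho-quinone methide to 2,2-dimethyl-2H-chromen-8-ol F2. Silylation (TBSCl, imidazole) would give tert-butyl[(2,2-dimethyl-2H-chromen-8-yl)oxy]dimethylsilane F3. Jacobsen epoxidation ((S,S)-(salen)MnCl, NaOCl, 4-phenylpyridine N-oxide) would give (3S,4S)-8-[(tert-butyldimethylsilyl)oxy]-3,4-epoxy-2,2-dimethylchromane F4. Hydrogenolysis of the benzylic C–O bond (H2, palladium on carbon, EtOAc) would then deliver 10, where the route is rejoined.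

**Step 7.** Facial discrimination by the ligand may be insufficient at the electron-rich, peri-substituted chromone, and the C2 configuration may erode through reversible ring opening. The fallback gives up catalyst control. From 12 and 14, the addition would be run with an achiral catalyst (Pd(OCOCF3)2, 2,2′-bipyridine) to give 15 together with (2R)-2-[(3S)-8-[(tert-butyldimethylsilyl)oxy]-3-hydroxy-2,2-dimethylchroman-6-yl]-5,7-bis(methoxymethoxy)chroman-4-one F5. The two are diastereomers, because C3 of the chroman is already fixed, and would be separated by chromatography. The unwanted epimer would be recycled with mild base (NaOAc, EtOH, 60 °C) through (E)-3-[(3S)-8-[(tert-butyldimethylsilyl)oxy]-3-hydroxy-2,2-dimethylchroman-6-yl]-1-[2-hydroxy-4,6-bis(methoxymethoxy)phenyl]prop-2-en-1-one F6, which re-closes to both epimers. The route is rejoined at 15.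

**Step 3.** Under acid the secondary allylic alcohol may ionise (dehydration or dihydrobenzofuran formation), or the β-hydroxy cation may undergo a 1,2-hydride shift to the ketone faster than the phenol adds. The fallback closes the ring without a free carbocation. From 7, acetal cleavage under milder acid (dilute HCl, MeOH, rt) would stop at catechol 8, here isolated. Silylation of the less hindered phenol (TBSCl, imidazole, CH2Cl2, −20 °C) would give 2-[(tert-butyldimethylsilyl)oxy]-6-[(2S)-2-hydroxy-3-methylbut-3-en-1-yl]phenol F7. Intramolecular alkoxymercuration (Hg(OCOCF3)2, THF, 0 °C) would give [(3S)-8-[(tert-butyldimethylsilyl)oxy]-3-hydroxy-2-methylchroman-2-yl]methylmercury trifluoroacetate F8 as both C2 epimers. Demercuration (NaBH4, DMF, 0 °C) would give 10 directly, so that step 4 falls away.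

**Further compounds**

F1 | step 2 | 1-[2,3-bis(methoxymethoxy)phenyl]-3-methylbut-2-en-1-ol (racemic) | CC(C)=CC(O)c1cccc(OCOC)c1OCOC
F2 | step 2 | 2,2-dimethyl-2H-chromen-8-ol | CC1(C)C=Cc2cccc(O)c2O1
F3 | step 2 | tert-butyl[(2,2-dimethyl-2H-chromen-8-yl)oxy]dimethylsilane | CC(C)(C)[Si](C)(C)Oc1cccc2C=CC(C)(C)Oc12
F4 | step 2 | (3S,4S)-8-[(tert-butyldimethylsilyl)oxy]-3,4-epoxy-2,2-dimethylchromane | CC(C)(C)[Si](C)(C)Oc1cccc2c1OC(C)(C)[C@H]3O[C@@H]23
F5 | step 7 | (2R)-2-[(3S)-8-[(tert-butyldimethylsilyl)oxy]-3-hydroxy-2,2-dimethylchroman-6-yl]-5,7-bis(methoxymethoxy)chroman-4-one | CC(C)(C)[Si](C)(C)Oc1cc([C@H]2CC(=O)c3c(OCOC)cc(OCOC)cc3O2)cc2c1OC(C)(C)[C@@H](O)C2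
F6 | step 7 | (E)-3-[(3S)-8-[(tert-butyldimethylsilyl)oxy]-3-hydroxy-2,2-dimethylchroman-6-yl]-1-[2-hydroxy-4,6-bis(methoxymethoxy)phenyl]prop-2-en-1-one | CC(C)(C)[Si](C)(C)Oc1cc(/C=C/C(=O)c3c(OCOC)cc(OCOC)cc3O)cc2c1OC(C)(C)[C@@H](O)C2
F7 | step 3 | 2-[(tert-butyldimethylsilyl)oxy]-6-[(2S)-2-hydroxy-3-methylbut-3-en-1-yl]phenol | C=C(C)[C@@H](O)Cc1cccc(O[Si](C)(C)C(C)(C)C)c1O
F8 | step 3 | [(3S)-8-[(tert-butyldimethylsilyl)oxy]-3-hydroxy-2-methylchroman-2-yl]methylmercury trifluoroacetate (both C2 epimers) | CC(C)(C)[Si](C)(C)Oc1cccc2c1OC(C)(C[Hg]OC(=O)C(F)(F)F)[C@@H](O)C2
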